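Benzofuran numbering is used throughout. Ring A is the benzo ring, ring B the furan and ring C the 3,4,5-trimethoxyphenyl group.
The retrosynthesis first adds a hydroxyl at C4 and then cuts ring A at C6–C7, C4–C5 and C3a–C4. C7 bears OMe and is bonded to furan carbon C7a, so it is the carbene carbon of a methoxy(2-furyl)carbene chromium complex. C6–H and C5–CHO are the two carbons of a terminal alkyne with a masked formyl group, and C4 is a CO ligand.
The last cut is the C2–aryl bond between rings B and C, which leads back to 3-methyl-2-furoic acid and an aryl bromide.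
Forward order: rings B and C are bought and joined by decarboxylative arylation, the free furan α-carbon is turned into the carbene, and ring A is closed by benzannulation. The acetal is then opened and the C4 oxygen is removed through its triflate.
Stereochemistry: there is none to set, because the target is achiral with no stereocentre and no configurable double bond.

Key step: step 3

Step 1
Reactants: 1 3-methylfuran-2-carboxylic acid; 2 5-bromo-1,2,3-trimethoxybenzene
Product: 3 3-methyl-2-(3,4,5-trimethoxyphenyl)furan
Conditions: 1 (2 equiv), Pd[P(t-Bu)3]2 (5 mol %), n-Bu4NCl (1 equiv), Cs2CO3 (1.5 equiv), DMF, 170 °C (microwave)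
Reagents that add atoms: none
Why: This is a decarboxylative cross-coupling of a heteroaromatic 2-carboxylic acid with an aryl bromide, in which the Ar–Pd–Br species from oxidative addition to zerovalent palladium attacks the carboxylate-bearing furan carbon, CO2 leaves and reductive elimination forms the ring B–ring C bond, while the C3 methyl group blocks arylation next to the acid and the excess of 1 limits a second arylation at the free α-carbon.

Step 2
Reactants: 3 3-methyl-2-(3,4,5-trimethoxyphenyl)furan; 4 chromium hexacarbonyl
Product: 7 pentacarbonyl{methoxy[4-methyl-5-(3,4,5-trimethoxyphenyl)furan-2-yl]methylidene}chromium, via furyllithium 5 (not isolated), via lithium acylpentacarbonylchromate 6 (not isolated)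
Conditions: n-BuLi, THF, −78 to 0 °C; Cr(CO)6, 0 °C to rt; solvent removed; Me3OBF4, CH2Cl2, 0 °C to rt
Reagents that add atoms: trimethyloxonium tetrafluoroborate (Me3OBF4), C[O+](C)C.F[B-](F)(F)F
Why: This is a Fischer carbene synthesis, in which n-BuLi removes the single furan α-hydrogen (the most acidic C–H bond of 3), the furyllithium adds to a CO ligand of Cr(CO)6, and the hard methylating agent alkylates the resulting acylmetalate on oxygen.

Step 3
Reactants: 7 pentacarbonyl{methoxy[4-methyl-5-(3,4,5-trimethoxyphenyl)furan-2-yl]methylidene}chromium; 8 3,3-diethoxyprop-1-yne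
Product: 10 5-(diethoxymethyl)-7-methoxy-3-methyl-2-(3,4,5-trimethoxyphenyl)-1-benzofuran-4-ol, via tricarbonylchromium arene complex 9 (not isolated)
Conditions: 8 (2 equiv), degassed THF, 55 °C, Ar; then air, Et2O, rt; quick filtration through Et3N-washed silica
Reagents that add atoms: none
Why: This is a Dötz benzannulation, the reaction type by which methoxy(2-furyl)carbene complexes of zerovalent chromium and terminal alkynes are known to give 4-hydroxy-7-methoxybenzofurans. Heating expels one CO from 7, alkyne 8 binds at the free site and inserts into the Cr=C bond (C6–C7), and a CO ligand then migrates onto the new carbene carbon (C4–C5) to give a chromium-bound furyl vinylketene. Ring A, the only ring formed, closes by six-electron electrocyclisation of that ketene onto the furan β-carbon (C3a–C4), and tautomerisation of the resulting dienone gives the phenol as its Cr(CO)3 complex 9, from which air removes the metal. No stereocentre is created. The selectivity needed is the orientation of insertion, and it is secured by the size difference on the alkyne: the CH(OEt)2-bearing carbon stays away from the carbene substituents and ends next to the CO-derived C4, while the terminal CH bonds to C7; the site of closure is unambiguous because the carbene-bearing furan carbon has a single C–H neighbour. An alkoxy carbene on chromium in THF at moderate temperature favours CO insertion over five-membered ring formation, and strong oxidants are kept out of the work-up because they would take the hydroquinone monoether to the quinone.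

Step 4
Reactants: 10 5-(diethoxymethyl)-7-methoxy-3-methyl-2-(3,4,5-trimethoxyphenyl)-1-benzofuran-4-ol
Product: 11 4-hydroxy-7-methoxy-3-methyl-2-(3,4,5-trimethoxyphenyl)-1-benzofuran-5-carbaldehyde
Conditions: 1 M HCl, THF, rt
Reagents that add atoms: water, O
Why: This acid-catalysed acetal hydrolysis is made very easy by the ortho hydroxyl and the para furan oxygen, which stabilise the oxocarbenium ion, and it is placed here on purpose because the hydrogen-bonded salicylaldehyde 11 resists air oxidation far better than 10 and any aldehyde already formed while 10 is handled converges on the same product.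

Step 5
Reactants: 11 4-hydroxy-7-methoxy-3-methyl-2-(3,4,5-trimethoxyphenyl)-1-benzofuran-5-carbaldehyde
Product: 12 5-formyl-7-methoxy-3-methyl-2-(3,4,5-trimethoxyphenyl)-1-benzofuran-4-yl trifluoromethanesulfonate
Conditions: Tf2O, pyridine, CH2Cl2, 0 °C to rt
Reagents that add atoms: trifluoromethanesulfonic anhydride (Tf2O), O=S(=O)(OS(=O)(=O)C(F)(F)F)C(F)(F)F
Why: This is an O-sulfonylation of a phenol, routine for salicylaldehydes, in which the small and very electrophilic reagent reaches the C4 oxygen between the C3 methyl and C5 formyl groups and no other group in 11 is nucleophilic enough to compete.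

Step 6
Reactants: 12 5-formyl-7-methoxy-3-methyl-2-(3,4,5-trimethoxyphenyl)-1-benzofuran-4-yl trifluoromethanesulfonate
Product: 13 ocophyllal B, 7-methoxy-3-methyl-2-(3,4,5-trimethoxyphenyl)-1-benzofuran-5-carbaldehyde
Conditions: Pd(OAc)2 (5 mol %), dppp (10 mol %), HCO2H, Et3N, DMF, 80 °C
Reagents that add atoms: none
Why: This is a palladium-catalysed transfer hydrogenolysis of an aryl triflate with formate, in which zerovalent palladium inserts into the C4–O bond activated by the ortho formyl group, formate displaces triflate and loses CO2 to leave an Ar–Pd–H species, and reductive elimination gives C4–H, the chelating diphosphine being suited to triflates flanked on both sides while the aldehyde, the aryl ethers and the benzofuran are left alone.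

Compound list
1 | 3-methylfuran-2-carboxylic acid | Cc1ccoc1C(=O)O | starting material
2 | 5-bromo-1,2,3-trimethoxybenzene | COc1cc(Br)cc(OC)c1OC | starting material
3 | 3-methyl-2-(3,4,5-trimethoxyphenyl)furan | Cc1ccoc1-c1cc(OC)c(OC)c(OC)c1 | intermediate
4 | chromium hexacarbonyl, Cr(CO)6 | O=C=[Cr](=C=O)(=C=O)(=C=O)(=C=O)=C=O | starting material
5 | [4-methyl-5-(3,4,5-trimethoxyphenyl)furan-2-yl]lithium | [Li]c1cc(C)c(-c2cc(OC)c(OC)c(OC)c2)o1 | intermediate
6 | lithium pentacarbonyl{[4-methyl-5-(3,4,5-trimethoxyphenyl)furan-2-yl]oxidomethylidene}chromate | [Li+].[O-]C(=[Cr](=C=O)(=C=O)(=C=O)(=C=O)=C=O)c1cc(C)c(-c2cc(OC)c(OC)c(OC)c2)o1 | intermediate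
7 | pentacarbonyl{methoxy[4-methyl-5-(3,4,5-trimethoxyphenyl)furan-2-yl]methylidene}chromium | COC(=[Cr](=C=O)(=C=O)(=C=O)(=C=O)=C=O)c1cc(C)c(-c2cc(OC)c(OC)c(OC)c2)o1 | intermediate
8 | 3,3-diethoxyprop-1-yne | C#CC(OCC)OCC | starting material
9 | tricarbonyl{η6-[5-(diethoxymethyl)-7-methoxy-3-methyl-2-(3,4,5-trimethoxyphenyl)-1-benzofuran-4-ol]}chromium, metal on ring A (written as arene and Cr(CO)3 fragment joined by a dot) | CCOC(OCC)c1cc(OC)c2oc(-c3cc(OC)c(OC)c(OC)c3)c(C)c2c1O.O=C=[Cr](=C=O)=C=O | intermediate
10 | 5-(diethoxymethyl)-7-methoxy-3-methyl-2-(3,4,5-trimethoxyphenyl)-1-benzofuran-4-ol | CCOC(OCC)c1cc(OC)c2oc(-c3cc(OC)c(OC)c(OC)c3)c(C)c2c1O | intermediate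
11 | 4-hydroxy-7-methoxy-3-methyl-2-(3,4,5-trimethoxyphenyl)-1-benzofuran-5-carbaldehyde | O=Cc1cc(OC)c2oc(-c3cc(OC)c(OC)c(OC)c3)c(C)c2c1O | intermediate
12 | 5-formyl-7-methoxy-3-methyl-2-(3,4,5-trimethoxyphenyl)-1-benzofuran-4-yl trifluoromethanesulfonate | O=Cc1cc(OC)c2oc(-c3cc(OC)c(OC)c(OC)c3)c(C)c2c1OS(=O)(=O)C(F)(F)F | intermediate
13 | ocophyllal B, 7-methoxy-3-methyl-2-(3,4,5-trimethoxyphenyl)-1-benzofuran-5-carbaldehyde | COc1cc(-c2oc3c(OC)cc(C=O)cc3c2C)cc(OC)c1OC | target

Total step count: 6. Longest linear sequence: 6 steps (from 1 or 2 to 13).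

Steps most likely to fail

Step 3 is the riskiest.
- **What may go wrong:** After alkyne insertion the vinylcarbene may bypass CO insertion and close a five-membered ring. The propargylic acetal may also lose ethoxide at the electrophilic metal centre and draw the complex into decomposition.
- **Fallback:** The carbene and the ring A disconnection are kept, but the alkyne substituent is taken at a lower oxidation level, so no ionisable acetal is present.
- **Course:** It sets out from 7, which is heated in THF with commercial tert-butyldimethyl(prop-2-yn-1-yloxy)silane to give the tricarbonylchromium complex of the silyl ether phenol F1. Air then frees 5-{[tert-butyl(dimethyl)silyl]oxymethyl}-7-methoxy-3-methyl-2-(3,4,5-trimethoxyphenyl)-1-benzofuran-4-ol F2. Tf2O and pyridine convert it into the silyl ether C4 triflate F3, and HF·pyridine in THF removes the silyl group to give the hydroxymethyl triflate F4. MnO2 in CH2Cl2 oxidises the benzylic alcohol, and the route is rejoined at 12.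

Step 2 comes second.
- **What may go wrong:** Deprotonation may spread from the furan α-carbon to the ring C positions ortho to a methoxy group or to the C3 methyl group, so that a mixture of organolithiums meets Cr(CO)6.
- **Fallback:** C–H deprotonation is replaced by halogen–metal exchange at a position fixed beforehand.
- **Course:** It sets out from 3, which NBS in DMF at 0 °C brominates at the free, most electron-rich α-carbon to give 2-bromo-4-methyl-5-(3,4,5-trimethoxyphenyl)furan F5. Bromine–lithium exchange with n-BuLi in THF at −78 °C then gives the furyllithium, and the route is rejoined at 5.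

Step 6 comes third.
- **What may go wrong:** Formate or amine may attack the sulfur of the electron-poor ortho-formyl triflate and return the phenol. The free aldehyde may also be reduced or decarbonylated on palladium during a slow reaction.
- **Fallback:** The deoxygenation is run on the electron-richer, aldehyde-masked series, with the aldehyde unmasked last.
- **Course:** It sets out from 10, which N-phenylbis(trifluoromethanesulfonimide) and Cs2CO3 in DMF (base only, no acid present) convert into the acetal triflate F6. Pd(OAc)2, dppp, HCO2H and excess Et3N in DMF then give 5-(diethoxymethyl)-7-methoxy-3-methyl-2-(3,4,5-trimethoxyphenyl)-1-benzofuran F7. 1 M HCl in THF opens the acetal, and the route is rejoined at 13.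

Further compounds
F1 | step 3 | tricarbonyl{η6-[5-{[tert-butyl(dimethyl)silyl]oxymethyl}-7-methoxy-3-methyl-2-(3,4,5-trimethoxyphenyl)-1-benzofuran-4-ol]}chromium | CC(C)(C)[Si](C)(C)OCc1cc(OC)c2oc(-c3cc(OC)c(OC)c(OC)c3)c(C)c2c1O.O=C=[Cr](=C=O)=C=O
F2 | step 3 | 5-{[tert-butyl(dimethyl)silyl]oxymethyl}-7-methoxy-3-methyl-2-(3,4,5-trimethoxyphenyl)-1-benzofuran-4-ol | CC(C)(C)[Si](C)(C)OCc1cc(OC)c2oc(-c3cc(OC)c(OC)c(OC)c3)c(C)c2c1O
F3 | step 3 | 5-{[tert-butyl(dimethyl)silyl]oxymethyl}-7-methoxy-3-methyl-2-(3,4,5-trimethoxyphenyl)-1-benzofuran-4-yl trifluoromethanesulfonate | CC(C)(C)[Si](C)(C)OCc1cc(OC)c2oc(-c3cc(OC)c(OC)c(OC)c3)c(C)c2c1OS(=O)(=O)C(F)(F)F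
F4 | step 3 | 5-(hydroxymethyl)-7-methoxy-3-methyl-2-(3,4,5-trimethoxyphenyl)-1-benzofuran-4-yl trifluoromethanesulfonate | OCc1cc(OC)c2oc(-c3cc(OC)c(OC)c(OC)c3)c(C)c2c1OS(=O)(=O)C(F)(F)F
F5 | step 2 | 2-bromo-4-methyl-5-(3,4,5-trimethoxyphenyl)furan | Brc1cc(C)c(-c2cc(OC)c(OC)c(OC)c2)o1
F6 | step 6 | 5-(diethoxymethyl)-7-methoxy-3-methyl-2-(3,4,5-trimethoxyphenyl)-1-benzofuran-4-yl trifluoromethanesulfonate | CCOC(OCC)c1cc(OC)c2oc(-c3cc(OC)c(OC)c(OC)c3)c(C)c2c1OS(=O)(=O)C(F)(F)F
F7 | step 6 | 5-(diethoxymethyl)-7-methoxy-3-methyl-2-(3,4,5-trimethoxyphenyl)-1-benzofuran | CCOC(OCC)c1cc(OC)c2oc(-c3cc(OC)c(OC)c(OC)c3)c(C)c2c1
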